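## The problem

The target is an unsymmetrical bicoumarin. Unit A is a 7-hydroxycoumarin that carries the bridging oxygen at C6, unit B is a 6,7-dihydroxycoumarin that carries it at C5, and one diaryl ether oxygen is the only link between the two benzopyranones. There is no stereocentre, so nothing has to be controlled in space and the whole difficulty is regiochemical. Seven oxygens sit on the two benzene rings, three of them contiguous on ring B (C5, C6, C7). The ether carbon C5 lies between the ring-fusion carbon C4a and C6, so the ether has to be made at a doubly ortho-substituted position. The three hydroxyls that end up free must be kept distinct from the one oxygen that becomes the bridge, on rings where several positions are similarly activated. The finished polyphenol is delicate: the catechol of unit B and the oxygen-rich ring A oxidise in air and in base, both lactones open in aqueous alkali, and both C3=C4 bonds are Michael acceptors. The free phenols should therefore appear late and meet no oxidant. The feature that opens the problem is that each ring has a hydroxyl ortho to its ether carbon: C7–OH beside C6 in unit A and C6–OH beside C5 in unit B. A formyl group at each of these carbons can serve three purposes in turn: on ring B it can only be introduced next to a free C5 hydroxyl, which fixes its place; on ring A it activates an ortho fluoride towards that same hydroxyl; and at the end both formyl carbons can be exchanged for oxygen by aryl migration.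

## Retrosynthesis

Primed locants count the carbons of the benzene ring that becomes ring A from its ether carbon C1'.

**Target 12 to tetraphenol 9 and ethyl propiolate 10.** The C4–C4a and O1–C2 bonds of pyranone A are cut. The ring left behind is a 4-aryloxyresorcinol, and resorcinols substituted at C4 are annulated para to one hydroxyl and ortho to the other, which here is C5' and leads to the 6-aryloxy-7-hydroxy pattern. Removing pyranone B instead would gain nothing, because unit B can be bought with its lactone in place. Keeping lactone A through the ether formation would require a coumarin that already carries fluorine and a formyl group on its benzene ring, which is not an article of commerce. The forward reaction must prefer C5' of ring A over C8 of the lactone-deactivated ring B and over the phenolic oxygens.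

**Tetraphenol 9 to bis-phenol 8.** Two O–CH3 bonds are cut. Methyl is the smallest group that survives base, heat and peracid and still falls to one reagent at the end. The precursor has only two free hydroxyls and is far less oxidisable than 9.

**Bis-phenol 8 to dialdehyde 6 (key disconnection).** The C6–O bond of unit B and the C2'–O bond of ring A (the later C7–O of unit A) are each traced back to a C–CHO bond. Direct hydroxylation of a diaryl ether would not distinguish the open positions. Assembling the ether from rings that already bear these oxygens would mean coupling an unactivated aryl halide with one hydroxyl of a catechol-type partner. With carbon in place of oxygen, the position of each future hydroxyl is fixed by ordinary carbonyl chemistry, and the same substituents help to build the ether. The forward step must make aryl migrate in preference to hydride at both aldehydes and must spare the coumarin double bond.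

**Dialdehyde 6 to salicylaldehyde-type phenol 4 and fluoroaldehyde 5.** The C1'–O bond of the bridge is cut. The formyl group ortho to fluorine in 5 makes this an SNAr, so no metal catalyst is needed for a bond to a hindered phenol oxygen. The opposite cut, at C5–O of unit B, would need a leaving group at C5 of the coumarin and is kept in reserve. Both fragments are simple: 5 is bought and 4 is two steps from a commercial coumarin. The forward reaction asks a chelated, doubly ortho-substituted phenoxide to attack a fluoride that is only moderately activated.

**Phenol 4 to 5-hydroxy-7-methoxycoumarin 2.** The C6–CHO bond is cut. An ortho-specific formylation through the phenoxide can only reach C6, because the other ortho carbon is C4a. A formylation not guided by the hydroxyl would have to choose between C6 and C8.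

**Monomethyl ether 2 to 5,7-dihydroxycoumarin 1.** The O7–CH3 bond is cut. The C7 hydroxyl must be masked so that only the C5 oxygen directs the formylation and enters the ether. The forward step relies on the higher acidity and easier access of the C7 hydroxyl.

## Roads not taken

**Alternative 1:** Ring B is cut at C5–C6 and C4a–C8a. In the forward direction 1,4-dimethoxy-1,3-bis(trimethylsilyloxy)buta-1,3-diene A3 adds to 3-(2,4-dimethoxyphenoxy)prop-2-ynal A2, and loss of methanol gives the fully substituted salicylaldehyde A1.
- Merits: the crowded ether at C5 is installed as an aryloxy alkyne before ring B exists, so no hindered SNAr is needed. The polarity of the two partners places the nucleophilic diene terminus on the oxygen-bearing alkyne carbon, which delivers C6–OMe, C7–OH and C8a–OH correctly differentiated. The oxygens of ring A are simply bought, so no oxidation step is required. In these respects it is better than the chosen plan.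
- Weak points: A2 is a push–pull ynol ether aldehyde that needs several steps to make and is prone to hydration and polymerisation. A3 is more hindered at its reacting terminus than the parent diene and must be made fresh. After A1 there remain a lactonisation for pyranone B, the demethylation and the same ring A annulation as in step 6, so the endgame is no easier.
- Comparison: about three steps to each partner and four after the key step, against six in all. The chosen plan offers stable, purchasable building blocks and the shorter line in return for its harder ether formation.

**Alternative 2:** Both C8a–O1 bonds are cut. In the forward direction the (E,E)-bis-cinnamic acid A5 is isomerised to the Z acids under a flavin photocatalyst in air, and each carboxylate oxygen closes onto C8a of its own ring to give the trimethyl ether A4 of the target.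
- Merits: it is the shortest road, roughly four steps (ether formation, double chain extension, photocyclisation, demethylation) against six. Both pyranones close in one operation, and the ether is made from an unhindered, more nucleophilic phenoxide than 4. On step count and convergence it is better than the chosen plan.
- Weak points: the oxidative lactonisation is established for single, simple electron-rich cinnamic acids, and here it must succeed twice in one molecule. Ring A of A5 has two open ortho positions, and closure at the one between the side chain and the ether would give the 8-aryloxy isomer, a regiochemical question that has no counterpart in the chosen plan. The product coumarins absorb light and can react further.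
- Comparison: the chosen plan is longer, but each oxygen is placed by a formyl carbon whose position is unambiguous, and every step is a ground-state reaction with close precedent.

**Alternative 3:** Ring A is cut at C8–C8a, C6–C7 and C4a–C8a. In the forward direction racemic 2-[(6,7-dimethoxy-2-oxo-2H-chromen-5-yl)oxy]but-3-enoyl chloride A7 is dehydrochlorinated by an amine base to a ketene. The ketene adds to ethoxyacetylene A8, and the vinylcyclobutenone opens and recloses by 6π electrocyclisation to the phenol A6.
- Merits: ring A is formed with its oxygens differentiated, the hydroxyl para to the ether free and the ortho oxygen masked as an ethyl ether. The final pyranone annulation would then run on a monophenol with one activated site, which is cleaner than step 6 on tetraphenol 9. The bridge is made by alkylating 5-hydroxy-6,7-dimethoxy-2H-chromen-2-one A9 at an sp3 carbon and not by SNAr.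
- Weak points: A9 already contains the 5,6,7-trioxygenated ring, so the C6 oxygen of unit B becomes a separate multistep problem. A ketene must be generated beside a Michael-acceptor coumarin and can dimerise. A8 is volatile and costly, and three alkyl ethers must be removed at the end.
- Comparison: roughly nine or ten steps. The chosen plan needs a fallback for its last step, but it brings in the C6 oxygen of unit B and the C7 oxygen of unit A in one operation from two commercial aromatics.

Key step: step 4

Remark: compounds 1, 5 and 10 are taken as purchased; primed locants in 6, 8 and 9 count the ring A carbons from the ether carbon C1'.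

## Route

Step 1
Reactants: 1 5,7-dihydroxy-2H-chromen-2-one (5,7-dihydroxycoumarin)
Product: 2 5-hydroxy-7-methoxy-2H-chromen-2-one
Conditions: MeI (1.05 equiv), K2CO3 (1.0 equiv), acetone, rt
Reagents that add atoms: iodomethane, CI
Why: Williamson O-methylation with limiting reagent: the C7 hydroxyl is the more acidic (its phenoxide is conjugated para-quinonoid with the lactone carbonyl) and the less hindered (the C5 hydroxyl is peri to H4), so one equivalent of base and MeI should methylate O7 first, as is usual for partial alkylation of 5,7-dihydroxycoumarins. Bis-ether and unreacted 1 should be separable by chromatography.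

Step 2
Reactants: 2 5-hydroxy-7-methoxy-2H-chromen-2-one
Product: 4 5-hydroxy-7-methoxy-2-oxo-2H-chromene-6-carbaldehyde, via 6-hydroxymethyl phenol 3 (not isolated)
Conditions: MgCl2 (2 equiv), Et3N (4 equiv), (CH2O)n (6 equiv), MeCN, reflux; then 1 M HCl
Reagents that add atoms: paraformaldehyde (as formaldehyde), C=O
Why: Casiraghi–Skattebøl ortho-formylation: the magnesium phenoxide of 2 delivers formaldehyde through a six-membered chelate to the only free ortho carbon, C6 (the other ortho carbon is the ring fusion C4a), giving 3, which a second formaldehyde oxidises to the aldehyde by hydride transfer. C6 is further activated by the flanking C7 methoxyl, and C8 is para to the phenoxide and out of reach of the chelate.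

Step 3
Reactants: 4 5-hydroxy-7-methoxy-2-oxo-2H-chromene-6-carbaldehyde, 5 2-fluoro-5-methoxybenzaldehyde
Product: 6 5-(2-formyl-4-methoxyphenoxy)-7-methoxy-2-oxo-2H-chromene-6-carbaldehyde
Conditions: Cs2CO3 (1.5 equiv), DMA, 110 °C, argon
Reagents that add atoms: none
Why: Nucleophilic aromatic substitution: the formyl group ortho to fluorine in 5 stabilises the Meisenheimer adduct and the caesium phenoxide of 4 is the nucleophile, the coupling of salicylaldehydes with 2-fluorobenzaldehydes to bis-formyl diaryl ethers being the direct precedent. The methoxyl para to fluorine and the chelated, doubly ortho-substituted phenoxide both slow the reaction, hence the caesium counter-ion, the dipolar aprotic solvent and heat.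

Step 4
Reactants: 6 5-(2-formyl-4-methoxyphenoxy)-7-methoxy-2-oxo-2H-chromene-6-carbaldehyde
Product: 8 6-hydroxy-5-(2-hydroxy-4-methoxyphenoxy)-7-methoxy-2H-chromen-2-one, via bis-formate 7 (not isolated)
Conditions: mCPBA (3 equiv), CH2Cl2, 0 °C to reflux; aq Na2SO3 wash; then Et3N (cat.), MeOH, rt
Reagents that add atoms: 3-chloroperoxybenzoic acid (mCPBA), O=C(OO)c1cccc(Cl)c1
Why: This is a Dakin-type Baeyer–Villiger oxidation run twice in one flask: mCPBA adds to each formyl group to give a peroxy hemiacetal (Criegee adduct), the aryl group migrates from carbon to the proximal peroxide oxygen as 3-chlorobenzoate leaves, and the two aryl formates of 7 are cleaved by base-catalysed methanolysis to the phenols of 8. The closest known reaction type is the peracid oxidation of ortho- and para-alkoxy- or aryloxybenzaldehydes to phenols through their formates, including the sequence in which a fluorobenzaldehyde first serves in an SNAr and is then oxidised. No ring is closed and no stereocentre is formed; two C–C bonds are exchanged for the C6–O bond of unit B and the C2'–O bond of ring A, the later C7–O bond of unit A. The selectivity needed is aryl over hydride migration: the ring B formyl group lies between the C5 aryloxy and C7 methoxy oxygens, whose lone pairs stabilise positive charge on the migrating carbon, and the ring A formyl group has the bridging oxygen ortho to it. The second requirement is chemoselectivity: the coumarin C3=C4 bond is an electron-poor enoate that an electrophilic peracid should not epoxidise, and the new phenols stay masked as formates until the excess oxidant has been reduced. Methanolysis with catalytic Et3N should be mild enough to leave the lactone closed.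

Step 5
Reactants: 8 6-hydroxy-5-(2-hydroxy-4-methoxyphenoxy)-7-methoxy-2H-chromen-2-one
Product: 9 5-(2,4-dihydroxyphenoxy)-6,7-dihydroxy-2H-chromen-2-one
Conditions: BBr3 (6 equiv), CH2Cl2, −78 °C to rt; then H2O, 0 °C, argon
Reagents that add atoms: none
Why: Lewis-acid cleavage of aryl methyl ethers: BBr3 complexes each methoxy oxygen and bromide removes the methyl group by SN2, while the diaryl ether (no sp3 carbon to attack) and the lactone remain, as in the routine conversion of methoxycoumarins to hydroxycoumarins. The excess allows for the two free phenols and the lactone carbonyl, and the air-sensitive tetraphenol is worked up and carried on under argon.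

Step 6
Reactants: 9 5-(2,4-dihydroxyphenoxy)-6,7-dihydroxy-2H-chromen-2-one, 10 ethyl prop-2-ynoate (ethyl propiolate)
Product: 12 6-[(6,7-dihydroxy-2-oxo-2H-chromen-5-yl)oxy]-7-hydroxy-2H-chromen-2-one, via Z-cinnamate 11 (not isolated)
Conditions: 10 (1.2 equiv), ZnCl2 (1.2 equiv), dioxane, 100 °C, argon
Reagents that add atoms: none
Why: Pechmann-type coumarin synthesis with a propiolate: ZnCl2-promoted hydroarylation of 10 by the resorcinol ring of 9 at C5' (para to the C2' hydroxyl, ortho to the C4' hydroxyl) gives Z-cinnamate 11 by anti addition across the alkyne, and 11 lactonises onto the C4' hydroxyl with loss of ethanol. 4-Substituted resorcinols give 6-substituted 7-hydroxycoumarins in this reaction because the carbon between the two hydroxyls is hindered, and C8 of unit B is deactivated by its lactone.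

## Compound list

1 | 5,7-dihydroxy-2H-chromen-2-one | Oc1cc(O)c2ccc(=O)oc2c1 | starting material
2 | 5-hydroxy-7-methoxy-2H-chromen-2-one | COc1cc(O)c2ccc(=O)oc2c1 | intermediate
3 | 5-hydroxy-6-(hydroxymethyl)-7-methoxy-2H-chromen-2-one | COc1cc2oc(=O)ccc2c(O)c1CO | intermediate (not isolated)
4 | 5-hydroxy-7-methoxy-2-oxo-2H-chromene-6-carbaldehyde | COc1cc2oc(=O)ccc2c(O)c1C=O | intermediate
5 | 2-fluoro-5-methoxybenzaldehyde | COc1ccc(F)c(C=O)c1 | starting material
6 | 5-(2-formyl-4-methoxyphenoxy)-7-methoxy-2-oxo-2H-chromene-6-carbaldehyde | COc1ccc(Oc2c(C=O)c(OC)cc3oc(=O)ccc23)c(C=O)c1 | intermediate
7 | 5-[2-(formyloxy)-4-methoxyphenoxy]-7-methoxy-2-oxo-2H-chromen-6-yl formate | COc1ccc(Oc2c(OC=O)c(OC)cc3oc(=O)ccc23)c(OC=O)c1 | intermediate (not isolated)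
8 | 6-hydroxy-5-(2-hydroxy-4-methoxyphenoxy)-7-methoxy-2H-chromen-2-one | COc1ccc(Oc2c(O)c(OC)cc3oc(=O)ccc23)c(O)c1 | intermediate
9 | 5-(2,4-dihydroxyphenoxy)-6,7-dihydroxy-2H-chromen-2-one | Oc1ccc(Oc2c(O)c(O)cc3oc(=O)ccc23)c(O)c1 | intermediate
10 | ethyl prop-2-ynoate | C#CC(=O)OCC | starting material
11 | ethyl (2Z)-3-{5-[(6,7-dihydroxy-2-oxo-2H-chromen-5-yl)oxy]-2,4-dihydroxyphenyl}prop-2-enoate | CCOC(=O)/C=C\c1cc(Oc2c(O)c(O)cc3oc(=O)ccc23)c(O)cc1O | intermediate (not isolated)
12 | 6-[(6,7-dihydroxy-2-oxo-2H-chromen-5-yl)oxy]-7-hydroxy-2H-chromen-2-one | O=c1ccc2cc(Oc3c(O)c(O)cc4oc(=O)ccc34)c(O)cc2o1 | target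

## Step count and least certain steps

Total step count: 6. Longest linear sequence: 6 steps (1 to 12).

**Step 4 (key step).** The most likely failure is hydride migration competing with aryl migration at the ring A aldehyde. That ring has only one ortho donor, the bridging oxygen, whose lone pair is shared with the electron-poor ring B, and its methoxyl is meta to the formyl group and gives no resonance help. The result would be carboxylic acid formation in place of the formate. A second risk is slow peracid addition to the ring B aldehyde, which is flanked on both sides, so that the double oxidation stalls halfway. The fallback replaces the ring A formyl group by acetyl, where only aryl and methyl compete for migration. It sets out from 4, which is coupled under the conditions of step 3 with commercial 1-(2-fluoro-5-methoxyphenyl)ethan-1-one to give 5-(2-acetyl-4-methoxyphenoxy)-7-methoxy-2-oxo-2H-chromene-6-carbaldehyde F1. Oxidation with mCPBA and catalytic CF3CO2H should give the mixed ester 2-{[6-(formyloxy)-7-methoxy-2-oxo-2H-chromen-5-yl]oxy}-5-methoxyphenyl acetate F2, which is not isolated, and methanolysis returns to the route at 8.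

**Step 3.** The most likely failure is low conversion, because the phenoxide of 4 is chelated to its formyl group, hindered on both sides and delocalised into the coumarin, while the fluoride of 5 is deactivated by its para methoxyl. Forcing the temperature invites base-induced decomposition of the aldehydes and opening of the lactone. The fallback reverses the polarity of the coupling and sets out from 4. Tf2O and pyridine convert it into 6-formyl-7-methoxy-2-oxo-2H-chromen-5-yl trifluoromethanesulfonate F3, an electron-poor electrophile. F3 is joined to commercial 2-hydroxy-5-methoxybenzaldehyde, a more nucleophilic phenol, by palladium-catalysed C–O coupling (Pd(OAc)2, 2-di-tert-butylphosphino-2',4',6'-triisopropylbiphenyl, K3PO4, toluene, 100 °C). Reductive elimination of a diaryl ether is favoured when the aryl group on palladium is electron-poor. The fallback returns to the route at 6.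

**Step 6.** The most likely failure is poor site selectivity among the nucleophilic positions of 9: oxygen addition of the catechol to the propiolate, attack at C8 of unit B or a second annulation, together with oxidative darkening of the tetraphenol on heating. The fallback builds pyranone A from an aldehyde and sets out from 8. Vilsmeier–Haack formylation (POCl3, DMF) should occur at C5', para to the free C2' hydroxyl and ortho to the methoxyl, to give 4-hydroxy-5-[(6-hydroxy-7-methoxy-2-oxo-2H-chromen-5-yl)oxy]-2-methoxybenzaldehyde F4. BBr3 then gives 5-[(6,7-dihydroxy-2-oxo-2H-chromen-5-yl)oxy]-2,4-dihydroxybenzaldehyde F5. A Wittig reaction with ethyl (triphenylphosphoranylidene)acetate in refluxing N,N-diethylaniline gives ethyl (2E)-3-{5-[(6,7-dihydroxy-2-oxo-2H-chromen-5-yl)oxy]-2,4-dihydroxyphenyl}prop-2-enoate F6, which isomerises and lactonises at that temperature and returns to the route at 12.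

**Step 2.** The most likely failure is sluggish hydroxymethylation, because the coumarin phenoxide is a weak nucleophile and C6 is flanked on both sides. Long heating then leads to O-methoxymethylation or to methanolysis of the lactone. The fallback changes from base-mediated magnesium phenoxide chemistry to a Lewis-acid Friedel–Crafts reaction. It sets out from 2, which is treated with dichloromethyl methyl ether and TiCl4 in CH2Cl2 at 0 °C (Rieche formylation). The titanium phenoxide directs the electrophile to the same ortho carbon, and aqueous work-up returns to the route at 4 without any new isolated compound.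

## Further compounds

F1 | step 4 | 5-(2-acetyl-4-methoxyphenoxy)-7-methoxy-2-oxo-2H-chromene-6-carbaldehyde | COc1ccc(Oc2c(C=O)c(OC)cc3oc(=O)ccc23)c(C(C)=O)c1
F2 | step 4 | 2-{[6-(formyloxy)-7-methoxy-2-oxo-2H-chromen-5-yl]oxy}-5-methoxyphenyl acetate | COc1ccc(Oc2c(OC=O)c(OC)cc3oc(=O)ccc23)c(OC(C)=O)c1
F3 | step 3 | 6-formyl-7-methoxy-2-oxo-2H-chromen-5-yl trifluoromethanesulfonate | COc1cc2oc(=O)ccc2c(OS(=O)(=O)C(F)(F)F)c1C=O
F4 | step 6 | 4-hydroxy-5-[(6-hydroxy-7-methoxy-2-oxo-2H-chromen-5-yl)oxy]-2-methoxybenzaldehyde | COc1cc(O)c(Oc2c(O)c(OC)cc3oc(=O)ccc23)cc1C=O
F5 | step 6 | 5-[(6,7-dihydroxy-2-oxo-2H-chromen-5-yl)oxy]-2,4-dihydroxybenzaldehyde | O=Cc1cc(Oc2c(O)c(O)cc3oc(=O)ccc23)c(O)cc1O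
F6 | step 6 | ethyl (2E)-3-{5-[(6,7-dihydroxy-2-oxo-2H-chromen-5-yl)oxy]-2,4-dihydroxyphenyl}prop-2-enoate | CCOC(=O)/C=C/c1cc(Oc2c(O)c(O)cc3oc(=O)ccc23)c(O)cc1O
F0 | step 2 | none | none
A1 | alternative 1 | 2-(2,4-dimethoxyphenoxy)-4,6-dihydroxy-3-methoxybenzaldehyde | O=Cc1c(O)cc(O)c(OC)c1Oc1ccc(OC)cc1OC
A2 | alternative 1 | 3-(2,4-dimethoxyphenoxy)prop-2-ynal | COc1ccc(OC#CC=O)c(OC)c1
A3 | alternative 1 | 1,4-dimethoxy-1,3-bis(trimethylsilyloxy)buta-1,3-diene (enol ether geometry not defined; it is lost on aromatisation) | COC=C(O[Si](C)(C)C)C=C(OC)O[Si](C)(C)C
A4 | alternative 2 | 6-[(6,7-dimethoxy-2-oxo-2H-chromen-5-yl)oxy]-7-methoxy-2H-chromen-2-one | O=c1ccc2cc(Oc3c(OC)c(OC)cc4oc(=O)ccc34)c(OC)cc2o1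
A5 | alternative 2 | (2E)-3-{2-[5-((1E)-2-carboxyethenyl)-2-methoxyphenoxy]-3,4-dimethoxyphenyl}prop-2-enoic acid | COc1ccc(/C=C/C(O)=O)cc1Oc1c(OC)c(OC)ccc1/C=C/C(O)=O
A6 | alternative 3 | 5-(2-ethoxy-4-hydroxyphenoxy)-6,7-dimethoxy-2H-chromen-2-one | CCOc1cc(O)ccc1Oc1c(OC)c(OC)cc2oc(=O)ccc12
A7 | alternative 3 | rac-2-[(6,7-dimethoxy-2-oxo-2H-chromen-5-yl)oxy]but-3-enoyl chloride | C=CC(Oc1c(OC)c(OC)cc2oc(=O)ccc12)C(Cl)=O
A8 | alternative 3 | ethoxyethyne (ethoxyacetylene) | CCOC#C
A9 | alternative 3 | 5-hydroxy-6,7-dimethoxy-2H-chromen-2-one | COc1cc2oc(=O)ccc2c(O)c1OC
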